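The ring atoms are numbered as follows: C1 and C4 are the carbonyls, C2 carries OMe, C3 carries H, C5 carries methyl and C6 carries the pentacosyl chain (C1′ onward). The route exploits the C5=C6 edge of the quinone ring, where the methyl group and the chain lie α and β to C4=O. Both C6–C1′ and C5–CH3 are therefore traced back to the vicinal difunctionalisation of an enone. The precursor is the C1 dimethyl monoketal 3,4,4-trimethoxycyclohexa-2,5-dienone, in which only C5=C6 is a free acceptor. In one flask, copper catalysis transfers the pentacosyl group from zinc and the resulting enolate is methylated. Acid-induced loss of methanol then rearomatises the ring, and oxidation gives the quinone.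

Key step: step 4

Remark: the target has no stereocentre and is achiral, so there is no enantiomer to choose. The sp3 intermediates of steps 4 and 5 are racemates, and one enantiomer is drawn.

Step 1
Reactants: 1 3,4-dimethoxyphenol
Product: 2 3,4,4-trimethoxycyclohexa-2,5-dien-1-one
Conditions: PhI(OAc)2 (1.05 equiv), MeOH, 0 °C → rt; NaHCO3 work-up
Reagents that add atoms: methanol, CO
Why: Iodine(III)-mediated oxidative dearomatisation of a 4-alkoxyphenol: two-electron oxidation makes the methoxy-bearing para carbon electrophilic, methanol adds there and the quinone dimethyl monoketal results, with no stereocentre formed.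

Step 2
Reactants: 3 1-bromodocosane; 4 allylmagnesium bromide
Product: 5 pentacos-1-ene
Conditions: 4 (1.5 equiv), Li2CuCl4 (3 mol %), THF/Et2O, 0 → 35 °C
Reagents that add atoms: allylmagnesium bromide 4, C=CC[Mg]Br
Why: Copper-catalysed Grignard cross-coupling with an unhindered primary alkyl bromide joins the C22 and C3 pieces, and the symmetrical allyl nucleophile can only give the terminal C25 alkene.

Step 3
Reactants: 5 pentacos-1-ene
Product: 7 dipentacosylzinc, via diethyl(pentacosyl)borane 6 (not isolated)
Conditions: Et2BH (1.1 equiv, from BH3·SMe2 + 2 Et3B), toluene, 0 → 40 °C; evaporate; Et2Zn (2 equiv), 0 °C → rt; 0.1 mbar, 45 °C; take up in toluene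
Reagents that add atoms: diethylborane, CCBCC (boron and ethyl groups, kept only in 6); diethylzinc, CC[Zn]CC (zinc of 7)
Why: Anti-Markovnikov hydroboration with the hindered dialkylborane puts boron on C1′, and boron–zinc exchange (transmetalation) with diethylzinc is pulled to the symmetrical, salt-free primary dialkylzinc by stripping off volatile triethylborane and excess diethylzinc.

Step 4
Reactants: 2 3,4,4-trimethoxycyclohexa-2,5-dien-1-one; 7 dipentacosylzinc; 8 iodomethane
Product: 10 (±)-trans-(5R*,6R*)-3,4,4-trimethoxy-6-methyl-5-pentacosylcyclohex-2-en-1-one, via pentacosylzinc dienolate 9 (not isolated)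
Conditions: Cu(OTf)2 (5 mol %), P(OEt)3 (10 mol %), 7 (1.3 equiv, added as a warm toluene solution), toluene, 0 °C → rt; then MeI (10 equiv), HMPA (6 equiv), 0 °C → rt; aq NH4Cl/NH3 (pH 8–9)
Reagents that add atoms: dipentacosylzinc 7, CCCCCCCCCCCCCCCCCCCCCCCCC[Zn]CCCCCCCCCCCCCCCCCCCCCCCCC; iodomethane 8, CI
Why: Alkyl transfer from 7 to copper(I) gives an alkylcopper species that π-binds the C5=C6 alkene of 2, forms C6–C1′ by oxidative addition at C6 and reductive elimination, and hands the enolate oxygen to zinc as 9, after which HMPA loosens the O–Zn aggregate so that C5 displaces iodide from 8 in an SN2 reaction. The closest known reaction types are the copper-catalysed 1,4-addition of dialkylzincs to benzoquinone monoketals and the tandem conjugate addition/α-alkylation of cyclic enones through alkylzinc enolates, so this is a three-component coupling and no ring is closed. C6 arises as a racemate because the catalyst is achiral and the two faces of planar 2 are enantiotopic, whereas C5 is set by the substrate, since 8 approaches the enolate face opposite the C6 chain and should favour the trans isomer. Site selectivity for C6 over C2 is secured by the C2 methoxy group, which turns C2=C3 into a fully β-substituted, electron-rich vinylogous ester, and the C1 ketal leaves C4=O as the only carbonyl, so a single enone can react. Enolate 9 has no β-leaving group because the ketal methoxy groups sit on C1, γ to C4, and the soft zinc–copper pair keeps 1,2-addition and electron-transfer reduction of 2 back to 1 in check. Both new centres are erased in step 5, so neither the diastereoselectivity nor the racemic nature matters for the achiral target.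

Step 5
Reactants: 10 (±)-trans-3,4,4-trimethoxy-6-methyl-5-pentacosylcyclohex-2-en-1-one
Product: 12 4,5-dimethoxy-2-methyl-3-pentacosylphenol, via cyclohexa-2,4-dienone tautomer 11 (not isolated)
Conditions: CSA (10 mol %), toluene, rt → 40 °C
Reagents that add atoms: none
Why: Acid-catalysed ionisation of the ketal to an oxocarbenium ion, loss of the C6 proton (E1 elimination of methanol) and keto–enol tautomerisation of 11 give the 4-methoxyphenol with aromatisation as driving force and both stereocentres erased, and any competing ketal hydrolysis would only lead to the corresponding hydroquinone, which step 6 oxidises to the same quinone.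

Step 6
Reactants: 12 4,5-dimethoxy-2-methyl-3-pentacosylphenol
Product: 13 2-methoxy-5-methyl-6-pentacosyl-1,4-benzoquinone (target)
Conditions: (NH4)2Ce(NO3)6 (2.3 equiv), MeCN/CH2Cl2/H2O, 0 °C → rt
Reagents that add atoms: water, O
Why: Ceric ammonium nitrate oxidative demethylation of a 4-methoxyphenol: two one-electron oxidations give a phenoxenium ion, water adds at the methoxy-bearing C1 and the hemiketal collapses with loss of methanol to the 1,4-quinone, while the C2 methoxy group stays as part of a vinylogous ester.

Compound list
1 | 3,4-dimethoxyphenol | COc1ccc(O)cc1OC | starting material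
2 | 3,4,4-trimethoxycyclohexa-2,5-dien-1-one | COC1=CC(=O)C=CC1(OC)OC | intermediate
3 | 1-bromodocosane | CCCCCCCCCCCCCCCCCCCCCCBr | starting material
4 | allylmagnesium bromide | C=CC[Mg]Br | starting material
5 | pentacos-1-ene | CCCCCCCCCCCCCCCCCCCCCCCC=C | intermediate
6 | diethyl(pentacosyl)borane | CCB(CC)CCCCCCCCCCCCCCCCCCCCCCCCC | intermediate
7 | dipentacosylzinc | CCCCCCCCCCCCCCCCCCCCCCCCC[Zn]CCCCCCCCCCCCCCCCCCCCCCCCC | intermediate
8 | iodomethane | CI | starting material
9 | pentacosylzinc dienolate of 3,4,4-trimethoxy-5-pentacosylcyclohex-2-en-1-one (racemic, one enantiomer drawn) | COC1=CC(O[Zn]CCCCCCCCCCCCCCCCCCCCCCCCC)=C[C@@H](CCCCCCCCCCCCCCCCCCCCCCCCC)C1(OC)OC | intermediate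
10 | (±)-trans-(5R*,6R*)-3,4,4-trimethoxy-6-methyl-5-pentacosylcyclohex-2-en-1-one (one enantiomer drawn) | C[C@H]1C(=O)C=C(OC)C(OC)(OC)[C@@H]1CCCCCCCCCCCCCCCCCCCCCCCCC | intermediate
11 | (±)-3,4-dimethoxy-6-methyl-5-pentacosylcyclohexa-2,4-dien-1-one (one enantiomer drawn) | C[C@H]1C(=O)C=C(OC)C(OC)=C1CCCCCCCCCCCCCCCCCCCCCCCCC | intermediate
12 | 4,5-dimethoxy-2-methyl-3-pentacosylphenol | COc1cc(O)c(C)c(CCCCCCCCCCCCCCCCCCCCCCCCC)c1OC | intermediate
13 | 2-methoxy-5-methyl-6-pentacosyl-1,4-benzoquinone (5-methoxy-2-methyl-3-pentacosylcyclohexa-2,5-diene-1,4-dione), achiral | CCCCCCCCCCCCCCCCCCCCCCCCCC1=C(C)C(=O)C=C(OC)C1=O | target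

Total step count: 6.
Longest linear sequence: 5 steps (3 → 5 → 7 → 10 → 12 → 13). The ring branch (1 → 2) joins at step 4.

Steps most likely to fail

Step 4. Methylation of the alkylzinc enolate may be slower than proton transfer. It may also be slower than Lewis-acid-induced loss of methanol, which would aromatise the ring prematurely. The low solubility of the waxy zinc reagent may slow the copper cycle enough for electron-transfer reduction of the ketal to compete. The fallback separates the two bond formations. Setting out from 2 and 7, only the copper-catalysed conjugate addition is run. The enolate is protonated with buffered aqueous NH4Cl to give (±)-3,4,4-trimethoxy-5-pentacosylcyclohex-2-en-1-one F1, which is isolated. Its γ-carbon is the quaternary ketal, so LDA (THF, −78 °C) can only deprotonate the CH2 next to the carbonyl, as in the Stork–Danheiser α′-alkylation of 3-alkoxyenones. The lithium enolate is far more nucleophilic than its zinc counterpart. It is methylated with 8 at low temperature, anti to the chain, and the route is rejoined at 10.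

Step 3. Boron-to-zinc exchange may be incomplete, or ethyl groups may not be fully stripped from the waxy mass, which would lead to competing ethyl transfer in the key step. The fallback avoids ethyl-bearing reagents altogether. Setting out from 5, radical-chain anti-Markovnikov hydrobromination (HBr, dibenzoyl peroxide, hexane; Kharasch peroxide effect) should give 1-bromopentacosane F2. Magnesium insertion in warm THF gives pentacosylmagnesium bromide F3. Transmetalation with ZnCl2 (0.5 equiv), precipitation of the magnesium salts with 1,4-dioxane and solvent exchange to toluene lead back to 7.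

Step 6. The waxy phenol may dissolve poorly in the aqueous medium, which would make the one-electron oxidation slow and heterogeneous and leave room for over-oxidation or ring nitration. The fallback uses a homogeneous, non-aqueous two-electron oxidation followed by hydrolysis. Setting out from 12, PhI(OAc)2 in MeOH/CH2Cl2 (the reaction type of step 1) should give 3,4,4-trimethoxy-6-methyl-5-pentacosylcyclohexa-2,5-dien-1-one F4. Mild hydrolysis of this ketal (aqueous oxalic acid, THF, rt) releases C1=O and rejoins the route at 13.

Further compounds
F1 | step 4 | (±)-3,4,4-trimethoxy-5-pentacosylcyclohex-2-en-1-one (one enantiomer drawn) | COC1=CC(=O)C[C@@H](CCCCCCCCCCCCCCCCCCCCCCCCC)C1(OC)OC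
F2 | step 3 | 1-bromopentacosane | CCCCCCCCCCCCCCCCCCCCCCCCCBr
F3 | step 3 | pentacosylmagnesium bromide | CCCCCCCCCCCCCCCCCCCCCCCCC[Mg]Br
F4 | step 6 | 3,4,4-trimethoxy-6-methyl-5-pentacosylcyclohexa-2,5-dien-1-one | COC1=CC(=O)C(C)=C(CCCCCCCCCCCCCCCCCCCCCCCCC)C1(OC)OC
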